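The numbers stand for no real mixture; no experiment stands behind them.

A one-step world, Q going to X and back, ends with X and Q in the ratio of the equilibrium constant, and since this step is exothermic, heat lowers that ratio as well as bringing the end sooner. These flasks are another matter, since Q also leaves irreversibly for Q2 and Q.Z, so an X that returns to Q can be lost.

| flask | Q | Z | temperature | time |
|---|---|---|---|---|
| violet | 0.30 M | 0.0300 M | 75 °C | 50 s |
| amber | 0.30 M | 0.0300 M | 15 °C | 50 s |
| teal | 0.30 M | 0.0300 M | 35 °C | 50 s |
| red | 0.30 M | 0.0300 M | 55 °C | 50 s |

    Q ⇌ L (K1 = 0.86, k1 = 0.024 /s, Ea1 = 72.0 kJ/mol, ΔH1 = −12.0 kJ/mol)
    Q ⇌ X (K2 = 5.9, k2 = 0.023 /s, Ea2 = 83.0 kJ/mol, ΔH2 = −90.0 kJ/mol)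
    2 Q → Q2 (k3 = 0.13 /M/s, Ea3 = 54.0 kJ/mol)
    Q + Z → Q.Z (k4 = 0.48 /M/s, Ea4 = 51.0 kJ/mol)
    (constants at 35 °C)

- percentages count the Q that a species holds: one Q2 counts as two
- two of one species on the left: rate k times its square, two consumed each time
- the list of constants is for 35 °C, to be carried to other temperatures by the activation energies and enthalpies

1. the best flask by amount of X, in percent of the Q charged; "all alike" if 1.5 percentage points covers them all (violet / amber / teal / red / all alike)
2. amount of X at the end, in percent of the Q charged, violet
3. amount of X at the end, in percent of the Q charged, amber
4. amount of X at the end, in percent of the Q charged, teal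
5. amount of X at the end, in percent of the Q charged, red

The reckoning here compares, for one X at one moment, the back step with the time allowed. The back rate constant of X, its forward constant over its equilibrium constant, multiplied by the run time, is the return number: how many times an X goes back to Q during the run. In teal, at the reference temperature, it is 0.195. The back step carries an activation energy of 173 kJ/mol, so the number climbs steeply with heat: 0.00180 in amber, 11.9 in red, 456 in violet.

Far below one, a flask keeps the X it has made, which is kinetic control. Far above one, the comparison drifts with the flask: Q falls while each X keeps returning at its fixed rate, so X follows Q down at the equilibrium ratio, which is thermodynamic control. That ratio is 0.694 in red and 0.104 in violet.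

One number is not enough, however. Amber has the lowest return number, yet its return number times its equilibrium constant, the forward number, is 0.121, so amber has had too little time. Teal's forward number is 1.15. With forward number more than one and return number less than one, teal is the pick of this reckoning, since amber's forward number is less than one and the return numbers of red and violet are more than one. The reckoning stops there: it gives no percentages and does not rank amber against red.

The forecast names teal, with 0.36% in violet, 7.5% in amber, 26% in teal and 7.5% in red, on the grounds that “Teal sits at the compromise”.

The best flask is teal, with 26.3% of the charged Q as X, against 7.47% in amber, 7.78% in red and 0.355% in violet, each within the forecast's tolerance. At the end of red, X stands to Q at 0.733. A repeat of violet at 50 °C has a return number of 4.48, more than one, and an equilibrium ratio of 1.16. That flask ends with 15.5% as X and 12.0% as Q, a ratio of 1.29.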